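**Plan**

1. Numbering used throughout: the 14-membered carbocycle is C1 (lactone O–CH) – C2 (CH–OAc) – C3 (CH–CH3) – C4/C5/C6 (CH2) – C7 (C(CH3)OH) – C8=C9 (E) – C10 (CH2) – C11 (C–CH3, oxirane) – C12 (oxirane CH) – C13 (CH2) – C14 (ring-fusion CH that carries the C(=CH2)–C(=O)O unit).
2. Retrosynthetic cuts, in order: the C11–C12 oxirane back to the E-alkene; then the ring bond C10–C11, giving an open chain with a vinyl oxirane (C7–C8 oxirane, C9=C10 vinyl) and an alkenylstannane at C11; then the lactone bond C14–C1, giving an α-hydroxy aldehyde (C1–C10, fragment 1) and a 2-(bromomethyl)enoate (C11–C14 plus the three lactone carbons, fragment 2).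
3. Enabling feature: the C7 carbinol and the C10 methylene are 1,4-related across the E-C8=C9 alkene, which is the retron of a vinyl oxirane opened at its alkene terminus. C7 is quaternary, so the derived π-allyl has no β-hydrogen to lose. C11, the methyl-bearing oxirane carbon, can be carried as the tin-bearing carbon of an E-alkene.
4. Forward: fragment 1 by syn-crotylboration, chain extension, carboalumination, asymmetric epoxidation and methylenation; fragment 2 by hydrozirconation, stannylation and a Baylis–Hillman-type homologation; union by a chelation-controlled indium allylation that also gives the cis γ-lactone; then the 14-membered ring by palladium-catalysed alkenylstannane/vinyl-oxirane coupling; epoxidation last.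
5. Stereochemistry: C2/C3 from the Brown (Z)-crotylboration; C7 from the Sharpless epoxidation (the C8 oxirane centre is expendable, either epimer would give the same π-allyl); C1/C14 from chelation by the C2 hydroxyl and the Z-geometry of the allyl bromide; E-C8=C9 from the syn π-allyl; C11/C12 from the Shi ketone.

Key step: step 19

Remark: minor diastereomers from incomplete enantioselectivity in steps 1 and 7 are expected to be separable at 12 or 25; the racemic carbinol centre of 22 disappears in step 16.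

**Route**

Step 1
Reactants: 1 2-[(tert-butyldimethylsilyl)oxy]acetaldehyde
Product: 3 (2R,3S)-1-[(tert-butyldimethylsilyl)oxy]-3-methylpent-4-en-2-ol, via borinate ester 2 (not isolated)
Conditions: cis-2-butene, KOt-Bu, n-BuLi, THF, −78 to −45 °C; (+)-Ipc2BOMe, −78 °C; BF3·OEt2; then 1, −78 °C; NaOH, H2O2, 0 °C to rt
Reagents that add atoms: cis-2-butene C/C=C\C
Why: Brown (Z)-crotylboration through a closed chair transition state, in which the Z-crotyl geometry should give the 2,3-syn relationship and the (+)-Ipc ligands (from (−)-α-pinene) should direct attack to the Re face of the aldehyde, setting C2 (R) and C3 (S) together.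

Step 2
Reactants: 3 (2R,3S)-1-[(tert-butyldimethylsilyl)oxy]-3-methylpent-4-en-2-ol
Product: 4 (2R,3S)-1,2-bis[(tert-butyldimethylsilyl)oxy]-3-methylpent-4-ene
Conditions: TBSOTf, 2,6-lutidine, CH2Cl2, −78 to 0 °C
Reagents that add atoms: tert-butyldimethylsilyl triflate CC(C)(C)[Si](C)(C)OS(=O)(=O)C(F)(F)F
Why: routine silylation of the secondary alcohol with a silyl triflate, needed because a free C2 alkoxide would cyclize onto the later C5 iodide; no stereocentre is touched.

Step 3
Reactants: 4 (2R,3S)-1,2-bis[(tert-butyldimethylsilyl)oxy]-3-methylpent-4-ene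
Product: 6 (3S,4R)-4,5-bis[(tert-butyldimethylsilyl)oxy]-3-methylpentan-1-ol, via alkyl-9-BBN adduct 5 (not isolated)
Conditions: 9-BBN, THF, 0 °C to rt; then NaOH, H2O2, 0 °C
Reagents that add atoms: hydrogen peroxide OO
Why: anti-Markovnikov hydroboration of the terminal alkene with 9-BBN followed by oxidation of the C–B bond with retention (hydroboration–oxidation) should give the primary alcohol at C5.

Step 4
Reactants: 6 (3S,4R)-4,5-bis[(tert-butyldimethylsilyl)oxy]-3-methylpentan-1-ol
Product: 7 (2R,3S)-1,2-bis[(tert-butyldimethylsilyl)oxy]-5-iodo-3-methylpentane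
Conditions: I2, PPh3, imidazole, CH2Cl2, 0 °C to rt
Reagents that add atoms: iodine II
Why: Appel-type iodination of the unhindered primary alcohol through its alkoxyphosphonium salt; silyl ethers are inert.

Step 5
Reactants: 7 (2R,3S)-1,2-bis[(tert-butyldimethylsilyl)oxy]-5-iodo-3-methylpentane
Product: 9 (6S,7R)-7,8-bis[(tert-butyldimethylsilyl)oxy]-6-methyloct-1-yne, via silylalkyne 8 (not isolated)
Conditions: 1-(trimethylsilyl)propyne, n-BuLi, THF, −78 to −20 °C; 7, DMPU, −78 °C to rt; then K2CO3 (cat.), MeOH, rt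
Reagents that add atoms: 1-(trimethylsilyl)propyne CC#C[Si](C)(C)C
Why: SN2 alkylation of the propargylic lithium reagent of 1-(trimethylsilyl)propyne by the primary iodide adds C6–C8, and methoxide then removes the alkynyl silyl group while the O-silyl ethers survive.

Step 6
Reactants: 9 (6S,7R)-7,8-bis[(tert-butyldimethylsilyl)oxy]-6-methyloct-1-yne
Product: 11 (2E,7S,8R)-8,9-bis[(tert-butyldimethylsilyl)oxy]-3,7-dimethylnon-2-en-1-ol, via alkenylalane 10 (not isolated)
Conditions: Me3Al, Cp2ZrCl2 (25 mol%), CH2Cl2, 0 °C to rt; then n-BuLi, THF, −78 °C; (CH2O)n, rt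
Reagents that add atoms: trimethylaluminium C[Al](C)C; formaldehyde (as paraformaldehyde) C=O
Why: Negishi zirconium-catalysed carboalumination adds methyl and aluminium syn across the terminal alkyne with methyl on the internal carbon, and hydroxymethylation of the derived alanate with retention should give the E-trisubstituted allylic alcohol (C7=C8, C9–OH).

Step 7
Reactants: 11 (2E,7S,8R)-8,9-bis[(tert-butyldimethylsilyl)oxy]-3,7-dimethylnon-2-en-1-ol
Product: 12 [(2S,3S)-3-[(4S,5R)-5,6-bis[(tert-butyldimethylsilyl)oxy]-4-methylhexyl]-3-methyloxiran-2-yl]methanol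
Conditions: Ti(OiPr)4 (10 mol%), L-(+)-diethyl tartrate (12 mol%), t-BuOOH, 4 Å molecular sieves, CH2Cl2, −20 °C
Reagents that add atoms: tert-butyl hydroperoxide CC(C)(C)OO
Why: Sharpless asymmetric epoxidation, in which the L-(+)-tartrate catalyst should deliver oxygen to the face of the E-allylic alcohol that gives the (2S,3S)-epoxy alcohol (as with geraniol), fixing the C7 centre with the S configuration of the later carbinol.

Step 8
Reactants: 12 [(2S,3S)-3-[(4S,5R)-5,6-bis[(tert-butyldimethylsilyl)oxy]-4-methylhexyl]-3-methyloxiran-2-yl]methanol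
Product: 13 (2R,3S)-3-[(4S,5R)-5,6-bis[(tert-butyldimethylsilyl)oxy]-4-methylhexyl]-3-methyloxirane-2-carbaldehyde
Conditions: Dess–Martin periodinane, NaHCO3, CH2Cl2, 0 °C
Reagents that add atoms: none
Why: buffered Dess–Martin oxidation of the primary alcohol, mild enough for an epoxy aldehyde (the descriptor at C8 changes by priority only).

Step 9
Reactants: 13 (2R,3S)-3-[(4S,5R)-5,6-bis[(tert-butyldimethylsilyl)oxy]-4-methylhexyl]-3-methyloxirane-2-carbaldehyde
Product: 14 (2S,3S)-2-[(4S,5R)-5,6-bis[(tert-butyldimethylsilyl)oxy]-4-methylhexyl]-3-ethenyl-2-methyloxirane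
Conditions: Ph3PCH3Br, KN(SiMe3)2, THF, 0 °C; then 13, −78 to 0 °C
Reagents that add atoms: methyltriphenylphosphonium bromide C[P+](c1ccccc1)(c1ccccc1)c1ccccc1.[Br-]
Why: Wittig methylenation of the epoxy aldehyde at low temperature, the standard entry to vinyl oxiranes, adds C10.

Step 10
Reactants: 14 (2S,3S)-2-[(4S,5R)-5,6-bis[(tert-butyldimethylsilyl)oxy]-4-methylhexyl]-3-ethenyl-2-methyloxirane
Product: 15 (2R,3S)-6-[(2S,3S)-3-ethenyl-2-methyloxiran-2-yl]-3-methylhexane-1,2-diol
Conditions: Bu4NF, THF, 0 °C to rt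
Reagents that add atoms: none
Why: fluoride cleaves both silyl ethers under non-acidic conditions that the acid-labile vinyl oxirane tolerates.

Step 11
Reactants: 15 (2R,3S)-6-[(2S,3S)-3-ethenyl-2-methyloxiran-2-yl]-3-methylhexane-1,2-diol
Product: 16 (2R,3S)-6-[(2S,3S)-3-ethenyl-2-methyloxiran-2-yl]-2-hydroxy-3-methylhexanal
Conditions: TEMPO (10 mol%), PhI(OAc)2, CH2Cl2, rt; used crude
Reagents that add atoms: none
Why: oxoammonium-mediated (TEMPO) oxidation is selective for the primary hydroxyl of the 1,2-diol and should give the α-hydroxy aldehyde without enolizing C2.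

Step 12
Reactants: 17 pent-3-yn-1-ol
Product: 19 (E)-4-iodopent-3-en-1-ol, via alkenylzirconocene 18 (not isolated)
Conditions: Cp2Zr(H)Cl (2.5 equiv), THF, rt to 40 °C; then I2, 0 °C
Reagents that add atoms: iodine II
Why: syn-hydrozirconation of the internal alkyne (one equivalent is consumed by the hydroxyl), equilibration with excess hydride toward zirconium on the less hindered methyl-bearing carbon, and iodinolysis with retention should give the E-iodide.

Step 13
Reactants: 19 (E)-4-iodopent-3-en-1-ol
Product: 20 (E)-4-(trimethylstannyl)pent-3-en-1-ol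
Conditions: Me3SnSnMe3, Pd(PPh3)4 (5 mol%), toluene, 80 °C
Reagents that add atoms: hexamethylditin C[Sn](C)(C)[Sn](C)(C)C
Why: palladium-catalysed stannylation of an alkenyl iodide with a ditin (oxidative addition, Sn–Sn transmetalation, reductive elimination) proceeds with retention of alkene geometry and tolerates the free alcohol.

Step 14
Reactants: 20 (E)-4-(trimethylstannyl)pent-3-en-1-ol
Product: 21 (E)-4-(trimethylstannyl)pent-3-enal
Conditions: Dess–Martin periodinane, NaHCO3, CH2Cl2, 0 °C; used at once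
Reagents that add atoms: none
Why: buffered Dess–Martin oxidation gives the β,γ-unsaturated aldehyde without base, so conjugation of the alkene and protodestannylation should be avoided.

Step 15
Reactants: 21 (E)-4-(trimethylstannyl)pent-3-enal
Product: 22 methyl (5E)-3-hydroxy-2-methylidene-6-(trimethylstannyl)hept-5-enoate (racemic)
Conditions: i-Bu2AlH, N-methylmorpholine N-oxide, THF, 0 °C; methyl propiolate; then 21, 0 °C to rt
Reagents that add atoms: methyl propiolate C#CC(=O)OC
Why: vinylalumination (hydroalumination of the propiolate to the α-aluminoacrylate, then carbonyl addition) gives the Baylis–Hillman-type adduct quickly and without amine base, which the isomerization-prone aldehyde would not survive.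

Step 16
Reactants: 22 methyl (5E)-3-hydroxy-2-methylidene-6-(trimethylstannyl)hept-5-enoate (racemic)
Product: 23 methyl (2Z,5E)-2-(bromomethyl)-6-(trimethylstannyl)hepta-2,5-dienoate
Conditions: CBr4, PPh3, CH2Cl2, −20 to 0 °C
Reagents that add atoms: carbon tetrabromide BrC(Br)(Br)Br
Why: Appel bromination of a Baylis–Hillman alcohol occurs with allylic transposition (SN2′) to the conjugated primary bromide, whose more stable Z isomer (chain cis to CH2Br) should predominate.

Step 17
Reactants: 16 (2R,3S)-6-[(2S,3S)-3-ethenyl-2-methyloxiran-2-yl]-2-hydroxy-3-methylhexanal; 23 methyl (2Z,5E)-2-(bromomethyl)-6-(trimethylstannyl)hepta-2,5-dienoate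
Product: 25 (4S,5R)-5-[(1R,2S)-5-[(2S,3S)-3-ethenyl-2-methyloxiran-2-yl]-1-hydroxy-2-methylpentyl]-3-methylidene-4-[(2E)-3-(trimethylstannyl)but-2-en-1-yl]oxolan-2-one, via hydroxy ester 24 (not isolated)
Conditions: In powder, THF/H2O 1:1, rt; then DBU (20 mol%), CH2Cl2, rt
Reagents that add atoms: none
Why: indium-mediated Barbier allylation in water, in which the allylindium should react through its γ-carbon (C14) in a chair-like transition state so that the Z-bromide gives the C14/C1 syn adduct, while indium chelated between the free C2 hydroxyl and the aldehyde oxygen gives the 1,2-syn diol (C1 R, C14 S); base-catalysed 5-exo-trig lactonization through the C1 hydroxyl then closes the cis γ-lactone.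

Step 18
Reactants: 25 (4S,5R)-5-[(1R,2S)-5-[(2S,3S)-3-ethenyl-2-methyloxiran-2-yl]-1-hydroxy-2-methylpentyl]-3-methylidene-4-[(2E)-3-(trimethylstannyl)but-2-en-1-yl]oxolan-2-one
Product: 26 (1R,2S)-5-[(2S,3S)-3-ethenyl-2-methyloxiran-2-yl]-2-methyl-1-[(2R,3S)-4-methylidene-5-oxo-3-[(2E)-3-(trimethylstannyl)but-2-en-1-yl]oxolan-2-yl]pentyl acetate
Conditions: Ac2O, pyridine, DMAP (cat.), CH2Cl2, 0 °C
Reagents that add atoms: acetic anhydride CC(=O)OC(C)=O
Why: routine acetylation of the only free (secondary) hydroxyl installs the C2 acetate before the ring closure, so no hydroxyl can compete for the π-allyl.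

Step 19
Reactants: 26 (1R,2S)-5-[(2S,3S)-3-ethenyl-2-methyloxiran-2-yl]-2-methyl-1-[(2R,3S)-4-methylidene-5-oxo-3-[(2E)-3-(trimethylstannyl)but-2-en-1-yl]oxolan-2-yl]pentyl acetate
Product: 27 (1R,2R,3S,7S,14S,8E,11E)-2-acetoxy-7-hydroxy-3,7,11-trimethylcyclotetradeca-8,11-diene cis-fused at C1/C14 to 3-methylideneoxolan-2-one (lactone oxygen on C1)
Conditions: PdCl2(MeCN)2 (10 mol%), DMF/H2O 20:1, rt, 0.002 M, slow addition of 26
Reagents that add atoms: none
Why: Zerovalent palladium formed in situ ionizes the vinyl oxirane with inversion to the syn π-allyl palladium alkoxide spanning C8–C10, the alkoxide (with water) activates the trimethylstannyl group, the alkenyl group is transferred to palladium with retention, and reductive elimination at the unsubstituted terminus C10 forms the C10–C11 bond. The closest known reactions are the palladium-catalysed, water-promoted 1,4-coupling of vinyl epoxides with alkenylstannanes (Stille type) and macrocyclic Stille couplings of alkenylstannanes with allylic electrophiles. The 14-membered carbocycle closes as a formal intramolecular SN2′ opening in which all three allyl carbons end inside the ring (endo mode, with the oxirane C–O bond broken exo). No stereocentre is created: C7 keeps its configuration because its C–O bond is never broken, the E-C8=C9 geometry follows from the syn π-allyl enforced by the bulky quaternary C7 substituent, and the E-C11=C12 geometry is carried over from the stannane. The step needs attack at C10 rather than C8 and cyclization rather than oligomerization; the quaternary C7 next to C8 shields the internal terminus and leaves no β-hydrogen for isomerization to a dienol or ketone, high dilution with slow addition favours ring closure, and the acetate and α-methylene lactone are inert under the neutral conditions.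

Step 20
Reactants: 27 (1R,2R,3S,7S,14S,8E,11E)-2-acetoxy-7-hydroxy-3,7,11-trimethylcyclotetradeca-8,11-diene cis-fused at C1/C14 to 3-methylideneoxolan-2-one
Product: 28 CNP0202356.4, the (1R,2R,3S,7S,11R,12R,14S,8E)-11,12-epoxide of 27
Conditions: D-fructose-derived Shi ketone (30 mol%), KHSO5 (Oxone), K2CO3, Bu4NHSO4, MeCN/dimethoxymethane/aq. Na2B4O7 buffer, 0 °C
Reagents that add atoms: potassium peroxymonosulfate [K+].[O-]S(=O)(=O)OO
Why: Shi epoxidation, in which the chiral dioxirane should attack the most electron-rich, E-trisubstituted C11=C12 alkene through a spiro transition state on the face that gives the (R,R)-oxirane (the sense known for E-disubstituted and trisubstituted alkenes), while C8=C9 is deactivated by the allylic hydroxyl and its quaternary neighbour and the α-methylene lactone is electron-poor.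

**Compound list**

1 | 2-[(tert-butyldimethylsilyl)oxy]acetaldehyde | CC(C)(C)[Si](C)(C)OCC=O | starting material
2 | diisopinocampheylborinate of alcohol 3 | CC(C)(C)[Si](C)(C)OC[C@H](OB([C@H]1C[C@H]2C[C@H](C2(C)C)[C@@H]1C)[C@H]1C[C@H]2C[C@H](C2(C)C)[C@@H]1C)[C@@H](C)C=C | intermediate
3 | (2R,3S)-1-[(tert-butyldimethylsilyl)oxy]-3-methylpent-4-en-2-ol | CC(C)(C)[Si](C)(C)OC[C@H](O)[C@@H](C)C=C | intermediate
4 | (2R,3S)-1,2-bis[(tert-butyldimethylsilyl)oxy]-3-methylpent-4-ene | CC(C)(C)[Si](C)(C)OC[C@H](O[Si](C)(C)C(C)(C)C)[C@@H](C)C=C | intermediate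
5 | 9-[(3S,4R)-4,5-bis[(tert-butyldimethylsilyl)oxy]-3-methylpentyl]-9-borabicyclo[3.3.1]nonane | CC(C)(C)[Si](C)(C)OC[C@H](O[Si](C)(C)C(C)(C)C)[C@@H](C)CCB1C2CCCC1CCC2 | intermediate
6 | (3S,4R)-4,5-bis[(tert-butyldimethylsilyl)oxy]-3-methylpentan-1-ol | CC(C)(C)[Si](C)(C)OC[C@H](O[Si](C)(C)C(C)(C)C)[C@@H](C)CCO | intermediate
7 | (2R,3S)-1,2-bis[(tert-butyldimethylsilyl)oxy]-5-iodo-3-methylpentane | CC(C)(C)[Si](C)(C)OC[C@H](O[Si](C)(C)C(C)(C)C)[C@@H](C)CCI | intermediate
8 | (6S,7R)-7,8-bis[(tert-butyldimethylsilyl)oxy]-6-methyl-1-(trimethylsilyl)oct-1-yne | CC(C)(C)[Si](C)(C)OC[C@H](O[Si](C)(C)C(C)(C)C)[C@@H](C)CCCC#C[Si](C)(C)C | intermediate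
9 | (6S,7R)-7,8-bis[(tert-butyldimethylsilyl)oxy]-6-methyloct-1-yne | CC(C)(C)[Si](C)(C)OC[C@H](O[Si](C)(C)C(C)(C)C)[C@@H](C)CCCC#C | intermediate
10 | dimethyl[(1E,6S,7R)-7,8-bis[(tert-butyldimethylsilyl)oxy]-2,6-dimethyloct-1-en-1-yl]alane | CC(C)(C)[Si](C)(C)OC[C@H](O[Si](C)(C)C(C)(C)C)[C@@H](C)CCC/C(C)=C/[Al](C)C | intermediate
11 | (2E,7S,8R)-8,9-bis[(tert-butyldimethylsilyl)oxy]-3,7-dimethylnon-2-en-1-ol | CC(C)(C)[Si](C)(C)OC[C@H](O[Si](C)(C)C(C)(C)C)[C@@H](C)CCC/C(C)=C/CO | intermediate
12 | [(2S,3S)-3-[(4S,5R)-5,6-bis[(tert-butyldimethylsilyl)oxy]-4-methylhexyl]-3-methyloxiran-2-yl]methanol | CC(C)(C)[Si](C)(C)OC[C@H](O[Si](C)(C)C(C)(C)C)[C@@H](C)CCC[C@]1(C)O[C@H]1CO | intermediate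
13 | (2R,3S)-3-[(4S,5R)-5,6-bis[(tert-butyldimethylsilyl)oxy]-4-methylhexyl]-3-methyloxirane-2-carbaldehyde | CC(C)(C)[Si](C)(C)OC[C@H](O[Si](C)(C)C(C)(C)C)[C@@H](C)CCC[C@]1(C)O[C@H]1C=O | intermediate
14 | (2S,3S)-2-[(4S,5R)-5,6-bis[(tert-butyldimethylsilyl)oxy]-4-methylhexyl]-3-ethenyl-2-methyloxirane | CC(C)(C)[Si](C)(C)OC[C@H](O[Si](C)(C)C(C)(C)C)[C@@H](C)CCC[C@]1(C)O[C@H]1C=C | intermediate
15 | (2R,3S)-6-[(2S,3S)-3-ethenyl-2-methyloxiran-2-yl]-3-methylhexane-1,2-diol | OC[C@H](O)[C@@H](C)CCC[C@]1(C)O[C@H]1C=C | intermediate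
16 | (2R,3S)-6-[(2S,3S)-3-ethenyl-2-methyloxiran-2-yl]-2-hydroxy-3-methylhexanal | O=C[C@H](O)[C@@H](C)CCC[C@]1(C)O[C@H]1C=C | intermediate
17 | pent-3-yn-1-ol | CC#CCCO | starting material
18 | (E)-alkenylzirconocene chloride of the zirconocene alkoxide of 17 (zirconium on C4 and on oxygen) | Cl[Zr](C1C=CC=C1)(C1C=CC=C1)/C(C)=C/CCO[Zr](Cl)(C1C=CC=C1)C1C=CC=C1 | intermediate
19 | (E)-4-iodopent-3-en-1-ol | I/C(C)=C/CCO | intermediate
20 | (E)-4-(trimethylstannyl)pent-3-en-1-ol | C[Sn](C)(C)/C(C)=C/CCO | intermediate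
21 | (E)-4-(trimethylstannyl)pent-3-enal | C[Sn](C)(C)/C(C)=C/CC=O | intermediate
22 | methyl (5E)-3-hydroxy-2-methylidene-6-(trimethylstannyl)hept-5-enoate (racemic) | C[Sn](C)(C)/C(C)=C/CC(O)C(=C)C(=O)OC | intermediate
23 | methyl (2Z,5E)-2-(bromomethyl)-6-(trimethylstannyl)hepta-2,5-dienoate | C[Sn](C)(C)/C(C)=C/C/C=C(\CBr)C(=O)OC | intermediate
24 | methyl (3S,4R,5R,6S)-9-[(2S,3S)-3-ethenyl-2-methyloxiran-2-yl]-4,5-dihydroxy-6-methyl-2-methylidene-3-[(2E)-3-(trimethylstannyl)but-2-en-1-yl]nonanoate | COC(=O)C(=C)[C@H](C/C=C(C)/[Sn](C)(C)C)[C@@H](O)[C@H](O)[C@@H](C)CCC[C@]1(C)O[C@H]1C=C | intermediate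
25 | (4S,5R)-5-[(1R,2S)-5-[(2S,3S)-3-ethenyl-2-methyloxiran-2-yl]-1-hydroxy-2-methylpentyl]-3-methylidene-4-[(2E)-3-(trimethylstannyl)but-2-en-1-yl]oxolan-2-one | C=C1C(=O)O[C@@H]([C@H](O)[C@@H](C)CCC[C@]2(C)O[C@H]2C=C)[C@H]1C/C=C(C)/[Sn](C)(C)C | intermediate
26 | (1R,2S)-5-[(2S,3S)-3-ethenyl-2-methyloxiran-2-yl]-2-methyl-1-[(2R,3S)-4-methylidene-5-oxo-3-[(2E)-3-(trimethylstannyl)but-2-en-1-yl]oxolan-2-yl]pentyl acetate | C=C1C(=O)O[C@@H]([C@H](OC(C)=O)[C@@H](C)CCC[C@]2(C)O[C@H]2C=C)[C@H]1C/C=C(C)/[Sn](C)(C)C | intermediate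
27 | (1R,2R,3S,7S,14S,8E,11E)-2-acetoxy-7-hydroxy-3,7,11-trimethylcyclotetradeca-8,11-diene cis-fused at C1/C14 to 3-methylideneoxolan-2-one (plan numbering) | C=C1C(=O)O[C@H]2[C@H](OC(C)=O)[C@@H](C)CCC[C@](C)(O)/C=C/C/C(C)=C/C[C@@H]12 | intermediate
28 | CNP0202356.4, (1R,2R,3S,7S,11R,12R,14S,8E)-2-acetoxy-11,12-epoxy-7-hydroxy-3,7,11-trimethylcyclotetradec-8-ene cis-fused at C1/C14 to 3-methylideneoxolan-2-one (plan numbering) | C=C1C(=O)O[C@H]2[C@H](OC(C)=O)[C@@H](C)CCC[C@](C)(O)/C=C/C[C@@]3(C)O[C@@H]3C[C@@H]12 | target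

**Step count**

Total: 20 steps. Longest linear sequence: 15 steps (steps 1–11, then 17–20); fragment 2 takes 5 steps (12–16).

**Steps most likely to fail**

Step 19 (ring closure). The alkenyl group may be delivered to the internal allyl carbon C8, or through an anti π-allyl to give the Z-alkene, and intermolecular coupling or protodestannylation may outrun cyclization. The fallback sets out from 14 and comes back at 27; it closes the same bond from a pre-formed E-allylic acetate, so the alkene geometry is fixed before the ring is made. Vinyl oxirane 14 is opened with acetic acid under Pd(PPh3)4 catalysis (intermolecular 1,4-addition) to the E-configured hydroxy allylic acetate F1. Desilylation with Bu4NF buffered with acetic acid gives the triol monoacetate F2, and TEMPO/PhI(OAc)2 oxidation gives the α-hydroxy aldehyde F3. Indium-mediated union with 23 in aqueous THF gives the hydroxy ester F4, which is lactonized with DBU to the lactone F5. Acetylation of the secondary hydroxyl (the tertiary C7 hydroxyl stays free) gives the diacetate F6. The coupling of the allylic acetate with the alkenylstannane (Pd2(dba)3, LiCl, DMF, high dilution) then gives 27.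

Step 17 (fragment union). The vinyl oxirane may be opened hydrolytically and the stannane protonated in the weakly acidic aqueous medium; chelation control may erode (Felkin-type attack, C1 epimer); lactonization may occur through the C2 hydroxyl. The fallback sets out from 16 and 23 and comes back at 25; it replaces the aqueous Barbier reaction by a pre-formed organometallic reagent in an aprotic medium. Bromide 23 is converted with zinc dust and LiCl in THF at 0 °C into the allylzinc bromide F7. An excess of F7 is added at −78 °C to 16 in THF, so that the first equivalent of zinc binds the C2 alkoxide and the aldehyde oxygen in a five-membered chelate before the chair-like addition. This should give 24, which is lactonized with DBU as before to 25.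

Step 20 (epoxidation). The folded macrocycle may oppose the catalyst and give poor facial selectivity, the C8=C9 alkene may be oxidized as well, and the basic medium may cleave the acetate. The fallback sets out from 27 and comes back at 28; it uses a two-step halohydrin route that places the oxygen on the face opposite to the one attacked by the electrophile, the reverse of a direct peracid or dioxirane epoxidation on the same exposed face. NBS in aqueous THF at 0 °C should attack the most electron-rich C11=C12 alkene, and water opens the bromonium ion at the tertiary C11 to give the bromohydrin F8. K2CO3 in acetone then closes the oxirane by displacement of bromide at C12 with inversion, giving 28.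

Further compounds
F1 | step 19 | (2E,4S,8S,9R)-9,10-bis[(tert-butyldimethylsilyl)oxy]-4-hydroxy-4,8-dimethyldec-2-en-1-yl acetate | CC(C)(C)[Si](C)(C)OC[C@H](O[Si](C)(C)C(C)(C)C)[C@@H](C)CCC[C@](C)(O)/C=C/COC(C)=O
F2 | step 19 | (2E,4S,8S,9R)-4,9,10-trihydroxy-4,8-dimethyldec-2-en-1-yl acetate | OC[C@H](O)[C@@H](C)CCC[C@](C)(O)/C=C/COC(C)=O
F3 | step 19 | (2E,4S,8S,9R)-4,9-dihydroxy-4,8-dimethyl-10-oxodec-2-en-1-yl acetate | O=C[C@H](O)[C@@H](C)CCC[C@](C)(O)/C=C/COC(C)=O
F4 | step 19 | methyl (3S,4R,5R,6S,10S,11E)-13-acetoxy-4,5,10-trihydroxy-6,10-dimethyl-2-methylidene-3-[(2E)-3-(trimethylstannyl)but-2-en-1-yl]tridec-11-enoate | COC(=O)C(=C)[C@H](C/C=C(C)/[Sn](C)(C)C)[C@@H](O)[C@H](O)[C@@H](C)CCC[C@](C)(O)/C=C/COC(C)=O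
F5 | step 19 | (2E,4S,8S,9R)-4,9-dihydroxy-4,8-dimethyl-9-[(2R,3S)-4-methylidene-5-oxo-3-[(2E)-3-(trimethylstannyl)but-2-en-1-yl]oxolan-2-yl]non-2-en-1-yl acetate | C=C1C(=O)O[C@@H]([C@H](O)[C@@H](C)CCC[C@](C)(O)/C=C/COC(C)=O)[C@H]1C/C=C(C)/[Sn](C)(C)C
F6 | step 19 | (2E,4S,8S,9R)-9-acetoxy-4-hydroxy-4,8-dimethyl-9-[(2R,3S)-4-methylidene-5-oxo-3-[(2E)-3-(trimethylstannyl)but-2-en-1-yl]oxolan-2-yl]non-2-en-1-yl acetate | C=C1C(=O)O[C@@H]([C@H](OC(C)=O)[C@@H](C)CCC[C@](C)(O)/C=C/COC(C)=O)[C@H]1C/C=C(C)/[Sn](C)(C)C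
F7 | step 17 | [(2Z,5E)-2-(methoxycarbonyl)-6-(trimethylstannyl)hepta-2,5-dien-1-yl]zinc bromide | C[Sn](C)(C)/C(C)=C/C/C=C(\C[Zn]Br)C(=O)OC
F8 | step 20 | (11R,12S)-12-bromo-11-hydroxy derivative of 27 (bromohydrin, hydroxyl on C11, bromine on C12) | C=C1C(=O)O[C@H]2[C@H](OC(C)=O)[C@@H](C)CCC[C@](C)(O)/C=C/C[C@@](C)(O)[C@@H](Br)C[C@@H]12
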